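(All runs come from a simulation with made-up constants; the scatter is artificial.)

The ring is the product I had to follow, and in these flasks it was already on its way out at the first sampling.

common to all: starting material 0.44 M
- larch: protic impurity 0.085 M; run made earlier
- oak: protic impurity 0.16 M; run made earlier
- ash: protic impurity 0.47 M; run made earlier
- Thursday's: protic impurity 0.0800 M; time 80 min
- Monday's: protic impurity 0.120 M; time 80 min
- Sunday's: protic impurity 0.200 M; time 80 min
- Saturday's: protic impurity 0.300 M; time 80 min
- Friday's: protic impurity 0.400 M; time 80 min

| run | time / min | ring / % |
|---|---|---|
| larch | 12.0 | 6.7 |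
| larch | 25.0 | 4.0 |
| larch | 30.0 | 2.4 |
| larch | 50.0 | 1.7 |
| larch | 60.0 | 1.0 |
| oak | 12.0 | 5.9 |
| oak | 25.0 | 2.0 |
| oak | 30.0 | 2.8 |
| oak | 50.0 | 0.8 |
| oak | 60.0 | 1.4 |
| ash | 12.0 | 3.9 |
| ash | 25.0 | 0.9 |
| ash | 30.0 | 1.1 |
| ash | 50.0 | 0.4 |
| ash | 60.0 | 0 |

(each reading ± 0.5 percentage points)

- percentages count the starting material that a species holds: one open dimer counts as two
- steps that have been proposed: ring -> over-reaction product; 2 starting material -> open dimer; starting material -> ring; starting material -> decomposition product; starting material + protic impurity -> quenched substrate
- "hardly changes" means that all values lie within two and a half points (for a concentration: within two and a half percent of the largest)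

- [ring] at the end for Thursday's, Monday's, Sunday's, Saturday's, Friday's, in this order
- how that number moves from the first to the last of them (hardly changes / rises all the way / falls, then rises / falls all the way / rises, then falls)

Of the first instants the readings say little, since nothing was sampled before 12.0 min. By then the larch run held 6.7% of ring, and the ash run, charged with more protic impurity, held less, 3.9%. So I took it that the impurity competed for starting material from the outset, as a step to quenched substrate beside the step to ring.

For the middle I asked what the fall of ring measures. I defined the fade constant of a run as the natural logarithm of the ring reading at 12.0 min over the reading at 25.0 min, divided by the time between them. The larch run gave 0.0397 min⁻¹, the oak run 0.0832 min⁻¹ and the ash run 0.113 min⁻¹. These are readings, and the ash value rests on a small number with a scatter of 0.5 percentage points. A first-order decay of ring on its own should fade alike in each flask, but the ash run faded faster than the larch run. So I treated ring as a steady-state intermediate whose level follows the starting material that feeds it, and I read the fade constant as the rate at which that starting material is used.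

For the end I carried each constant unchanged from the reading at 25.0 min to 80 min. The larch run, charged close to Thursday's, gave 0.00198 M. The ash run gave 8.01 × 10⁻⁶ M, and Friday's, with less impurity than ash, should stand above that. I expected a steep fall along the row.

The forecast gave 0.0019 M, 0.0017 M, 0.00145 M, 0.0012 M and 0.001 M, so falls all the way, on the ground that “More impurity quenches more substrate, so less ring forms”. We agreed on the direction and on Thursday's, and parted at Friday's.

The flask gave 0.00176 M, 0.00146 M, 8.30 × 10⁻⁴ M, 2.46 × 10⁻⁴ M and 3.78 × 10⁻⁵ M: falls all the way.

    ring → over-reaction product (k = 0.00392 s⁻¹)
    2 starting material → open dimer (k = 8.84 × 10⁻⁴ M⁻¹ s⁻¹)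
    starting material → ring (k = 5.41 × 10⁻⁴ s⁻¹)
    starting material → decomposition product (k = 2.68 × 10⁻⁷ s⁻¹)
    starting material + protic impurity → quenched substrate (k = 0.00835 M⁻¹ s⁻¹)

From 40.0 min to 80.0 min, Thursday's ring faded at 0.0375 min⁻¹ and its starting material at 0.0367 min⁻¹, against 0.0397 min⁻¹ in the larch run. The half-life of ring by its step to over-reaction product, 2.9 min in Thursday's, is short against 80 min. That step is the largest single effect on Thursday's ring at the end: the run without it ended at 0.220 M of ring, against 0.00176 M. Over the same span Friday's ring faded at 0.0843 min⁻¹ and its starting material at 0.0836 min⁻¹, against 0.113 min⁻¹ in the ash run. That step is in part why Friday's ring stood so low: the run without it ended at 0.0892 M of ring, against 3.78 × 10⁻⁵ M.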